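**Retrosynthetic overview**
- The target is an acyclic, achiral ester of a saturated C20 acid with 2-phenylethanol. The strategy rests on the C10–C11 bond of the acyl chain, which lies at its exact midpoint and divides it into two ten-carbon halves.
- The saturated C10–C11 bond is traced back to a C10=C11 alkene, phenethyl icos-10-enoate, of either geometry.
- The C10=C11 bond is disconnected by cross-metathesis into phenethyl undec-10-enoate and 1-undecene, each of which gives up its terminal CH2 as ethene.
- The ester C(=O)–O bond is disconnected into undec-10-enoic acid and 2-phenylethanol.
- No ring is formed, since the phenyl ring arrives intact in 2-phenylethanol, and there is no stereocentre to set.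

Key step: step 2

Assumption: alkene 5 is named and drawn as its major E isomer but is carried forward as the E/Z mixture, because step 3 removes the double bond.

**Step 1**
Reactants: 1 undec-10-enoic acid; 2 2-phenylethanol
Product: 3 phenethyl undec-10-enoate
Conditions: 1 (1.1 equiv), TsOH·H2O (5 mol%), toluene, reflux, Dean–Stark; aq. NaHCO3 wash
Reagents that add atoms: none
Why: Fischer esterification of a primary alcohol with an unhindered acid, driven to completion by azeotropic removal of water, should leave the remote terminal alkene untouched under catalytic acid.

**Step 2**
Reactants: 3 phenethyl undec-10-enoate; 4 1-undecene
Product: 5 phenethyl (E)-icos-10-enoate (major isomer, accompanied by the Z isomer)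
Conditions: 4 (3 equiv), second-generation Grubbs catalyst RuCl2(=CHPh)(PCy3)(H2IMes) (2 mol%), 1,4-benzoquinone (10 mol%), CH2Cl2, 40 °C, Ar sparge; then ethyl vinyl ether; SiO2
Reagents that add atoms: none
Why: Olefin cross-metathesis: loss of PCy3 from the precatalyst gives a 14-electron ruthenium alkylidene that adds each terminal alkene in a [2+2] fashion to a ruthenacyclobutane, and cycloreversion passes the C10 and C11 alkylidene units between ruthenium methylidene and alkylidene carriers until the C10=C11 bond is formed. The closest known reaction type is cross-metathesis of a terminal alkenyl fatty ester with a 1-alkene, both partners being unhindered terminal olefins that homodimerise readily and whose homodimers re-enter the cycle. No ring is closed and no stereocentre is formed; the E isomer should predominate under thermodynamic control, and the geometry does not matter for the next step. The selectivity needed is cross-coupling over homodimerisation of the ester, which is statistical and is secured by the threefold excess of 4 and by sweeping out ethene in the argon stream; the hydrocarbon homodimer and the diester homodimer differ enough in polarity from 5 to be removed on silica. The position of the double bond, and with it the C20 chain length, is protected by 1,4-benzoquinone, which intercepts ruthenium hydride species that would otherwise migrate the alkenes before exchange. The ester carbonyl lies eight methylenes away from the alkene and cannot chelate the carbene.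

**Step 3**
Reactants: 5 phenethyl (E)-icos-10-enoate (E/Z mixture)
Product: 6 phenethyl icosanoate
Conditions: H2 (1 atm), 10% Pd/C, EtOAc, rt
Reagents that add atoms: none
Why: Heterogeneous catalytic hydrogenation should saturate the unhindered 1,2-disubstituted alkene of both isomers to the same chain, while the homobenzylic ester C–O bond is not prone to hydrogenolysis and the phenyl ring is not reduced at ambient pressure.

**Compound list**
1 | undec-10-enoic acid | C=CCCCCCCCCC(=O)O | starting material
2 | 2-phenylethanol | OCCc1ccccc1 | starting material
3 | phenethyl undec-10-enoate | C=CCCCCCCCCC(=O)OCCc1ccccc1 | intermediate
4 | 1-undecene | C=CCCCCCCCCC | starting material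
5 | phenethyl (E)-icos-10-enoate (major isomer, carried with its Z isomer) | CCCCCCCCC/C=C/CCCCCCCCC(=O)OCCc1ccccc1 | intermediate
6 | phenethyl icosanoate | CCCCCCCCCCCCCCCCCCCC(=O)OCCc1ccccc1 | target

Total step count: 3
Longest linear sequence: 3 steps (1 → 3 → 5 → 6)

**Steps most likely to fail**

Step 2. The exchange may drift into homodimerisation of the ester, and hydride-mediated migration of the double bond before metathesis would give chain-length homologues that cannot be separated after hydrogenation. The fallback sets out from 3 and avoids metathesis. Anti-Markovnikov hydroboration of the terminal alkene with 9-BBN-H (THF, 0 °C to rt) should give phenethyl 11-(9-borabicyclo[3.3.1]nonan-9-yl)undecanoate F1, used without isolation. This is coupled with 1-bromononane (CCCCCCCCCBr) in an alkyl–alkyl Suzuki–Miyaura reaction (Pd(OAc)2, PCy3, K3PO4·H2O, THF, rt), which tolerates the ester. The coupling forms the C11–C12 bond of the saturated chain and comes back to the route at 6, so that 5 and step 3 are bypassed.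

Step 3. The hydrogenation may stall if ruthenium or phosphine residues carried over from step 2 poison the palladium surface, and forcing it with pressure or heat could begin to saturate the phenyl ring. The fallback sets out from 5 and uses a metal-free reduction. Diimide F2 is generated in the flask from p-toluenesulfonyl hydrazide and sodium acetate (DME/H2O, reflux) and should transfer two hydrogen atoms to the alkene in a concerted syn fashion. It does not touch the ester or the arene, and the route is rejoined at 6.

Step 1. Conversion may stop short at equilibrium, and prolonged heating with acid could lead to self-etherification of the alcohol or migration of the terminal double bond. The fallback sets out from 1 and uses irreversible acylation. Oxalyl chloride with catalytic DMF (CH2Cl2, 0 °C to rt) should give undec-10-enoyl chloride F3. This is treated with 2, Et3N and catalytic DMAP (CH2Cl2, 0 °C) to return to the route at 3.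

**Further compounds**
F1 | step 2 | phenethyl 11-(9-borabicyclo[3.3.1]nonan-9-yl)undecanoate | O=C(CCCCCCCCCCB1C2CCCC1CCC2)OCCc1ccccc1
F2 | step 3 | diimide | N=N
F3 | step 1 | undec-10-enoyl chloride | C=CCCCCCCCCC(=O)Cl
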